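**Retrosynthetic overview**

1. Numbering: C8 = acetoxy bridgehead, C8' = CH bridgehead, C7/C7' = aryl-bearing O–CH carbons on C8/C8', C9/C9' = OCH2 carbons on C8/C8'; ring A = C7'–O–C9–C8–C8', ring B = C7–O–C9'–C8'–C8.
2. Feature: C8 with its oxygen, C9 (a masked carboxyl) and the C8'–C9' arm (a masked CH2–CO2H) is C2 of (S)-malic acid, with C7 standing where the malic acid hydrogen was (retention).
3. Endgame disconnections: acetate and phenol silyl ethers; ring B ether at O–C9' (SN2 by the C7 hydroxyl); ring A ether at C7'–O (benzylic cation trapped by the C9 hydroxyl); C9 and C9' alcohols from ester and lactone carbonyls.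
4. C–C disconnections: C8'–C7' (aldol of the β-hydroxy lactone dianion with silylated vanillin) and C7–C8 (aldol of the dilithiated pivalaldehyde dioxolanone of malic acid with the same aldehyde, followed by lactonisation).
5. Ring order: ring B as γ-lactone (step 3), opened by reduction (step 6), ring A as ether (step 7), ring B as ether (step 8).

Key step: step 3

Assumption: the phenols are carried as triisopropylsilyl ethers so that they outlast methanolic HCl, lithium alkoxides and LiAlH4; compounds 11 and 12 are carried as C7' epimer pairs because step 7 forms that centre anew.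

Ar = 3-methoxy-4-(triisopropylsilyloxy)phenyl throughout.

**Route**

Step 1
Reactants: 1 (S)-malic acid; 2 pivalaldehyde
Product: 3 2-[(2S,4S)-2-tert-butyl-5-oxo-1,3-dioxolan-4-yl]acetic acid (cis: tert-butyl and CH2CO2H on the same ring face)
Conditions: TsOH·H2O (cat.), H2SO4 (cat.), pentane, reflux, Dean–Stark; recrystallisation
Reagents that add atoms: none
Why: Acid-catalysed acetalisation of the α-hydroxy acid unit is reversible only at the new acetal carbon, so the cis dioxolanone, favoured at equilibrium and the isomer that crystallises, should be obtained with the malic acid centre untouched.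

Step 2
Reactants: 4 vanillin
Product: 5 3-methoxy-4-(triisopropylsilyloxy)benzaldehyde
Conditions: iPr3SiCl, imidazole, DMF, rt
Reagents that add atoms: chlorotriisopropylsilane, CC(C)[Si](Cl)(C(C)C)C(C)C
Why: Imidazole-promoted O-silylation of a phenol is routine and removes the acidic proton that would quench the enolates of steps 3 and 5.

Step 3
Reactants: 3 2-[(2S,4S)-2-tert-butyl-5-oxo-1,3-dioxolan-4-yl]acetic acid; 5 3-methoxy-4-(triisopropylsilyloxy)benzaldehyde
Product: 8 (2S,5R,6R)-2-tert-butyl-6-Ar-1,3,7-trioxaspiro[4.4]nonane-4,8-dione, via dilithio carboxylate enolate 6 (not isolated), via aldol hydroxy acid 7 (not isolated)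
Conditions: LiN(SiMe3)2 (2.1 equiv), THF, −78 °C; then 5, −78 °C; 1 M HCl; then TsOH·H2O (cat.), CH2Cl2, rt; crystallisation or chromatography
Reagents that add atoms: none
Why: Two equivalents of base turn 3 into carboxylate enolate 6, planar at C8, and its lithium aldol addition to 5 forms C7–C8 of hydroxy acid 7; the closest known reaction type is the alkylation and aldol addition of tert-butyl dioxolanone enolates with self-regeneration of the stereocentre. C8 is set by the acetal carbon: the tert-butyl group shields its own face, the aldehyde adds trans to it, and C7 therefore takes the place of the former hydrogen with retention. C7 is set by a chair Zimmerman–Traxler arrangement with the aryl group equatorial, in which the CH2CO2Li arm (cis to OLi on the enolate) ends syn to the new hydroxyl, which places the aryl group cis to the C8 oxygen in ring B. Ring B then closes under acid by 5-exo-trig acyl substitution of the C7 hydroxyl on the C9' carboxyl, which locks C7 and C8 in a rigid spiro lactone from which a minor C7 epimer can be separated. The step needs enolisation at C8 and not at C8', secured by the carboxylate, which makes the C8' hydrogens non-acidic. It also needs one enolate face, secured by the tert-butyl group, and −78 °C to keep the enolate from self-condensation.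

Step 4
Reactants: 8 (2S,5R,6R)-2-tert-butyl-6-Ar-1,3,7-trioxaspiro[4.4]nonane-4,8-dione
Product: 9 methyl (2R,3R)-3-hydroxy-2-Ar-5-oxooxolane-3-carboxylate
Conditions: HCl (1.25 M in MeOH), 40 °C; evaporation
Reagents that add atoms: methanol, CO
Why: Acid-catalysed methanolysis of the acylal-type dioxolanone frees the C8 hydroxyl and gives the C9 methyl ester without breaking a bond to C7 or C8, while the γ-lactone is retained because five-ring closure is favoured on concentration and the C7 position is deactivated towards ionisation by the oxygen and ester on C8.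

Step 5
Reactants: 9 methyl (2R,3R)-3-hydroxy-2-Ar-5-oxooxolane-3-carboxylate; 5 3-methoxy-4-(triisopropylsilyloxy)benzaldehyde
Product: 11 methyl (2R,3R,4R)-3-hydroxy-4-[(RS)-hydroxy(Ar)methyl]-2-Ar-5-oxooxolane-3-carboxylate, via dilithio alkoxide enolate 10 (not isolated)
Conditions: LiN(iPr)2 (2.2 equiv), THF, −78 → −40 °C; then 5, −78 °C; AcOH, −78 °C
Reagents that add atoms: none
Why: In this Fráter–Seebach-type dianion aldol the C8 alkoxide cannot leave, so the lactone enolate does not undergo β-elimination, and the aldehyde should add to C8' on the face opposite the solvated C8–OLi group and the cis C7 aryl group, that is cis to the C9 ester as ring A requires; the C7' configuration is left open because step 7 sets it.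

Step 6
Reactants: 11 methyl (2R,3R,4R)-3-hydroxy-4-[(RS)-hydroxy(Ar)methyl]-2-Ar-5-oxooxolane-3-carboxylate
Product: 12 (1R,2S,3R,4RS)-2,3-bis(hydroxymethyl)-1,4-bis(Ar)butane-1,2,4-triol
Conditions: LiAlH4, THF, 0 °C; aq. KNaC4H4O6 (potassium sodium tartrate)
Reagents that add atoms: none
Why: Hydride reduction of the methyl ester and the lactone gives the C9 and C9' primary alcohols and frees the C7 hydroxyl with its C–O bond intact, so C7, C8 and C8' keep their configuration.

Step 7
Reactants: 12 (1R,2S,3R,4RS)-2,3-bis(hydroxymethyl)-1,4-bis(Ar)butane-1,2,4-triol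
Product: 13 (3S,4R,5S)-3-[(R)-hydroxy(Ar)methyl]-4-(hydroxymethyl)-5-Ar-oxolan-3-ol
Conditions: CSA (10 mol%), CH2Cl2, 0 °C; Et3N quench once 12 is consumed
Reagents that add atoms: none
Why: Acid-catalysed SN1 cyclodehydration ionises the C7' carbinol (cation stabilised by the para silyloxy aryl group) in preference to the C7 carbinol, which is deactivated by the hydroxyl on C8. The primary C9 hydroxyl traps the planar cation to close ring A, so both C7' epimers converge, and with the C8' hydrogen eclipsing the cation plane (minimal A(1,3) strain) the aryl group ends trans to the C9' hydroxymethyl group, which is also the more stable 2,3-trans tetrahydrofuran.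

Step 8
Reactants: 13 (3S,4R,5S)-3-[(R)-hydroxy(Ar)methyl]-4-(hydroxymethyl)-5-Ar-oxolan-3-ol
Product: 15 (1S,2R,5R,6S)-2,6-bis(Ar)-3,7-dioxabicyclo[3.3.0]octan-1-ol, via primary mesylate 14 (not isolated)
Conditions: MsCl (1.1 equiv), pyridine, 0 °C; then 40 °C
Reagents that add atoms: none
Why: Sulfonylation selects the only primary hydroxyl (C9'), and the neighbouring C7 hydroxyl displaces the mesylate in a 5-exo-tet intramolecular Williamson etherification that closes ring B cis-fused without breaking the C7–O bond, so C7 is retained; the tertiary hydroxyl could only form an oxetane.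

Step 9
Reactants: 15 (1S,2R,5R,6S)-2,6-bis(Ar)-3,7-dioxabicyclo[3.3.0]octan-1-ol
Product: 16 (1S,2R,5R,6S)-2,6-bis(Ar)-3,7-dioxabicyclo[3.3.0]octan-1-yl acetate
Conditions: Ac2O, DMAP, Et3N, CH2Cl2, 40 °C
Reagents that add atoms: acetic anhydride, CC(=O)OC(C)=O
Why: DMAP-catalysed acylation (Steglich-type acyl transfer) acetylates the tertiary bridgehead alcohol, the only free hydroxyl, under basic conditions that leave the benzylic ethers untouched.

Step 10
Reactants: 16 (1S,2R,5R,6S)-2,6-bis(Ar)-3,7-dioxabicyclo[3.3.0]octan-1-yl acetate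
Product: 17 1-acetoxypinoresinol, (1S,2R,5R,6S)-2,6-bis(4-hydroxy-3-methoxyphenyl)-3,7-dioxabicyclo[3.3.0]octan-1-yl acetate
Conditions: Bu4NF, AcOH (1:1), THF, 0 °C
Reagents that add atoms: none
Why: Fluoride cleaves the two aryl silyl ethers, and the acetic acid buffer protonates the phenoxides at once so that the hindered tertiary acetate and the benzylic ethers are not attacked.

**Compound list**

1 | (S)-malic acid | O[C@@H](CC(=O)O)C(=O)O | starting material
2 | pivalaldehyde | CC(C)(C)C=O | starting material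
3 | 2-[(2S,4S)-2-tert-butyl-5-oxo-1,3-dioxolan-4-yl]acetic acid | CC(C)(C)[C@H]1O[C@@H](CC(=O)O)C(=O)O1 | intermediate
4 | vanillin | COc1cc(C=O)ccc1O | starting material
5 | 3-methoxy-4-(triisopropylsilyloxy)benzaldehyde | COc1cc(C=O)ccc1O[Si](C(C)C)(C(C)C)C(C)C | intermediate
6 | dilithium 2-[(2S)-2-tert-butyl-5-oxido-1,3-dioxol-4-yl]acetate | CC(C)(C)[C@H]1OC(CC(=O)[O-])=C([O-])O1.[Li+].[Li+] | intermediate
7 | 2-[(2S,4R)-2-tert-butyl-4-[(R)-hydroxy(Ar)methyl]-5-oxo-1,3-dioxolan-4-yl]acetic acid | CC(C)(C)[C@H]1O[C@@]([C@H](O)c2ccc(O[Si](C(C)C)(C(C)C)C(C)C)c(OC)c2)(CC(=O)O)C(=O)O1 | intermediate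
8 | (2S,5R,6R)-2-tert-butyl-6-Ar-1,3,7-trioxaspiro[4.4]nonane-4,8-dione | CC(C)(C)[C@H]1O[C@@]2(CC(=O)O[C@@H]2c3ccc(O[Si](C(C)C)(C(C)C)C(C)C)c(OC)c3)C(=O)O1 | intermediate
9 | methyl (2R,3R)-3-hydroxy-2-Ar-5-oxooxolane-3-carboxylate | O[C@@]1(CC(=O)O[C@@H]1c2ccc(O[Si](C(C)C)(C(C)C)C(C)C)c(OC)c2)C(=O)OC | intermediate
10 | dilithium (2R,3R)-3-(methoxycarbonyl)-2-Ar-3-oxido-2,3-dihydrofuran-5-olate | [Li+].[Li+].[O-][C@@]1(C=C([O-])O[C@@H]1c2ccc(O[Si](C(C)C)(C(C)C)C(C)C)c(OC)c2)C(=O)OC | intermediate
11 | methyl (2R,3R,4R)-3-hydroxy-4-[(RS)-hydroxy(Ar)methyl]-2-Ar-5-oxooxolane-3-carboxylate (C7' epimer pair) | O[C@@]1([C@@H](C(O)c2ccc(O[Si](C(C)C)(C(C)C)C(C)C)c(OC)c2)C(=O)O[C@@H]1c3ccc(O[Si](C(C)C)(C(C)C)C(C)C)c(OC)c3)C(=O)OC | intermediate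
12 | (1R,2S,3R,4RS)-2,3-bis(hydroxymethyl)-1,4-bis(Ar)butane-1,2,4-triol (C7' epimer pair) | OC[C@](O)([C@H](O)c1ccc(O[Si](C(C)C)(C(C)C)C(C)C)c(OC)c1)[C@H](CO)C(O)c2ccc(O[Si](C(C)C)(C(C)C)C(C)C)c(OC)c2 | intermediate
13 | (3S,4R,5S)-3-[(R)-hydroxy(Ar)methyl]-4-(hydroxymethyl)-5-Ar-oxolan-3-ol | COc1cc([C@H]2OC[C@](O)([C@H](O)c3ccc(O[Si](C(C)C)(C(C)C)C(C)C)c(OC)c3)[C@@H]2CO)ccc1O[Si](C(C)C)(C(C)C)C(C)C | intermediate
14 | [(2S,3R,4S)-4-hydroxy-4-[(R)-hydroxy(Ar)methyl]-2-Ar-oxolan-3-yl]methyl methanesulfonate | COc1cc([C@H]2OC[C@](O)([C@H](O)c3ccc(O[Si](C(C)C)(C(C)C)C(C)C)c(OC)c3)[C@@H]2COS(C)(=O)=O)ccc1O[Si](C(C)C)(C(C)C)C(C)C | intermediate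
15 | (1S,2R,5R,6S)-2,6-bis(Ar)-3,7-dioxabicyclo[3.3.0]octan-1-ol | COc1cc([C@H]2OC[C@]3(O)[C@@H](c4ccc(O[Si](C(C)C)(C(C)C)C(C)C)c(OC)c4)OC[C@H]23)ccc1O[Si](C(C)C)(C(C)C)C(C)C | intermediate
16 | (1S,2R,5R,6S)-2,6-bis(Ar)-3,7-dioxabicyclo[3.3.0]octan-1-yl acetate | COc1cc([C@H]2OC[C@]3(OC(C)=O)[C@@H](c4ccc(O[Si](C(C)C)(C(C)C)C(C)C)c(OC)c4)OC[C@H]23)ccc1O[Si](C(C)C)(C(C)C)C(C)C | intermediate
17 | 1-acetoxypinoresinol | COc1cc([C@H]2OC[C@]3(OC(C)=O)[C@@H](c4ccc(O)c(OC)c4)OC[C@H]23)ccc1O | target

**Step count**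

Total steps: 10. Longest linear sequence: 9 steps (steps 1 and 3 to 10, from (S)-malic acid).

**Steps most likely to fail**

Step 3. The lithium aldol may show low simple diastereoselection at C7 (a boat or open arrangement competing with the chair), and the enolate may be lost by self-condensation before the aldehyde adds. The fallback sets out from 3 and 5 and comes back at 8; it makes C7 a ketone and sets it by hydride delivery. Aldehyde 5 is oxidised (Pinnick oxidation: NaClO2, NaH2PO4, 2-methyl-2-butene) to 3-methoxy-4-(triisopropylsilyloxy)benzoic acid F1, which (COCl)2 with catalytic DMF converts into 3-methoxy-4-(triisopropylsilyloxy)benzoyl chloride F2. Enolate 6, made from 3 as in step 3, is C-acylated by F2 at −78 °C trans to the tert-butyl group to give 2-[(2S,4R)-2-tert-butyl-4-[3-methoxy-4-(triisopropylsilyloxy)benzoyl]-5-oxo-1,3-dioxolan-4-yl]acetic acid F3. Reduction of the aryl ketone with Bu4NBH4 in CH2Cl2 (no chelation) is expected to follow the polar Felkin–Anh model, with the C8–O bond anti to hydride and the tied-back ring carbonyl as the small group, and to give 7; Zn(BH4)2 offers the chelate-controlled sense if the opposite face is needed. Hydroxy acid 7 then lactonises to 8 as in step 3.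

Step 5. The aldehyde may approach the enolate face cis to the C8 alkoxide, which gives the wrong C8' configuration, or the aldolate may revert by retro-aldol cleavage. The fallback sets out from 9 and comes back at 12; it replaces kinetic face selection by a lactonisation gate. After addition of 5 at −78 °C the aldolate mixture is allowed to warm to −20 °C, where retro-aldol and aldol addition should equilibrate the C8' epimers. Only the aldolate whose C7' arm is cis to the C9 ester can close ring A as a lactone, since a trans-fused bis-lactone is too strained. This gives (1R,2R,5R,6RS)-1-hydroxy-2,6-bis(Ar)-3,7-dioxabicyclo[3.3.0]octane-4,8-dione F4, which is separable from non-lactonised material. LiAlH4 in THF at 0 °C reduces F4 to pentaol 12.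

Step 7. The C7' cation may be captured by the secondary C7 hydroxyl to give a 2,5-diaryl tetrahydrofuran, the C7 carbinol may ionise with loss of its configuration, or C7' may drift towards the cis isomer on long exposure to acid. The fallback sets out from 11 and comes back at 13; it closes ring A while the C7 oxygen is still locked in lactone B. Hydroxyl-directed reduction of the α-hydroxy ester alone (BH3·SMe2, cat. NaBH4, THF) gives (3R,4S,5R)-4-hydroxy-3-[(RS)-hydroxy(Ar)methyl]-4-(hydroxymethyl)-5-Ar-oxolan-2-one F5. CSA in CH2Cl2 then ionises C7', and the C9 hydroxyl, the only one that can form a five-membered ring, closes ring A to give (1S,2R,5R,6S)-1-hydroxy-2,6-bis(Ar)-3,7-dioxabicyclo[3.3.0]octan-4-one F6. LiAlH4 reduces the lactone of F6 to triol 13, which enters step 8.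

Further compounds
F1 | step 3 | 3-methoxy-4-(triisopropylsilyloxy)benzoic acid | COc1cc(C(=O)O)ccc1O[Si](C(C)C)(C(C)C)C(C)C
F2 | step 3 | 3-methoxy-4-(triisopropylsilyloxy)benzoyl chloride | COc1cc(C(=O)Cl)ccc1O[Si](C(C)C)(C(C)C)C(C)C
F3 | step 3 | 2-[(2S,4R)-2-tert-butyl-4-[3-methoxy-4-(triisopropylsilyloxy)benzoyl]-5-oxo-1,3-dioxolan-4-yl]acetic acid | CC(C)(C)[C@H]1O[C@@](C(=O)c2ccc(O[Si](C(C)C)(C(C)C)C(C)C)c(OC)c2)(CC(=O)O)C(=O)O1
F4 | step 5 | (1R,2R,5R,6RS)-1-hydroxy-2,6-bis(Ar)-3,7-dioxabicyclo[3.3.0]octane-4,8-dione | COc1cc(C2OC(=O)[C@]3(O)[C@@H](c4ccc(O[Si](C(C)C)(C(C)C)C(C)C)c(OC)c4)OC(=O)[C@H]23)ccc1O[Si](C(C)C)(C(C)C)C(C)C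
F5 | step 7 | (3R,4S,5R)-4-hydroxy-3-[(RS)-hydroxy(Ar)methyl]-4-(hydroxymethyl)-5-Ar-oxolan-2-one | O[C@@]1([C@@H](C(O)c2ccc(O[Si](C(C)C)(C(C)C)C(C)C)c(OC)c2)C(=O)O[C@@H]1c3ccc(O[Si](C(C)C)(C(C)C)C(C)C)c(OC)c3)CO
F6 | step 7 | (1S,2R,5R,6S)-1-hydroxy-2,6-bis(Ar)-3,7-dioxabicyclo[3.3.0]octan-4-one | COc1cc([C@H]2OC[C@]3(O)[C@@H](c4ccc(O[Si](C(C)C)(C(C)C)C(C)C)c(OC)c4)OC(=O)[C@H]23)ccc1O[Si](C(C)C)(C(C)C)C(C)C
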